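## Retrosynthetic overview

1. The target comes from its C4 triethylsilyl ether; the lower triene is cut by a Heck disconnection into a C4‑vinyl epoxy enone and the (2E,4E)‑5‑bromopentadienamide of 2‑amino‑3‑hydroxycyclopentenone.
2. The upper enamide C2–N bond is cut (copper‑catalysed N‑vinylation) into a 2‑iodo enone and (2E,4E,6E)‑10‑methylundecatrienamide, itself made by Wittig/HWE chemistry from 4‑methylpentanal.
3. The epoxy enone comes from a cyclopentadiene adduct by retro‑Diels–Alder; the norbornene masks C2=C3 and makes one face of the ring convex.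
4. Key step: desymmetrising enantioselective Diels–Alder reaction of achiral 4‑silyloxy‑4‑vinylcyclohexadienone with cyclopentadiene, followed in the same flask by epoxidation. The new norbornene carbocycle and the oxirane close in one operation and C4, C5 and C6 are set, with the C4 oxygen trans to the oxirane as the target SMILES requires (4S,5S,6R).
5. Ring order: six‑membered ring bought as the quinone monoketal → norbornene ring and oxirane together → norbornene ring removed; the five‑membered enolone ring is bought as cyclopentane‑1,3‑dione.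

Assumption: the sense of induction of the (R)‑BINOL/TiCl2(OiPr)2 catalyst in the key cycloaddition is taken as drawn; if the first run gives the mirror‑image adduct, (S)‑BINOL is used and nothing else changes.

## Route

Step 1
Reactants: 1 4,4-dimethoxycyclohexa-2,5-dien-1-one; 2 vinylmagnesium bromide
Product: 5 4-ethenyl-4-[(triethylsilyl)oxy]cyclohexa-2,5-dien-1-one, via bromomagnesium alkoxide 3 (not isolated), via silyl ether ketal 4 (not isolated)
Conditions: THF, −78 °C; Et3SiOTf, 2,6-lutidine, −78 → 0 °C; 5% aq. oxalic acid, 0 °C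
Reagents that add atoms: triethylsilyl trifluoromethanesulfonate, CC[Si](CC)(CC)OS(=O)(=O)C(F)(F)F; water, O
Why: 1,2-Grignard addition to the cross-conjugated ketone of a quinone monoketal (the standard entry to p-quinols), O-silylation of the tertiary alkoxide and acid hydrolysis of the very labile bis-allylic dimethyl ketal give the dienone; 5 is Cs-symmetric, so no stereocentre is set.

Step 2
Reactants: 5 4-ethenyl-4-[(triethylsilyl)oxy]cyclohexa-2,5-dien-1-one; 6 cyclopenta-1,3-diene (freshly cracked)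
Product: 8 (1R,4S,4aR,6R,7S,8S,8aS)-6,7-epoxy-8-ethenyl-8-[(triethylsilyl)oxy]-1,4,4a,5,6,7,8,8a-octahydro-1,4-methanonaphthalen-5-one, via Diels–Alder enone 7 (not isolated)
Conditions: (R)-BINOL (11 mol%), TiCl2(OiPr)2 (10 mol%), 4 Å MS, CH2Cl2, −30 °C; then tBuOOH, DBU, 0 °C → rt, same flask
Reagents that add atoms: tert-butyl hydroperoxide, CC(C)(C)OO
Why: Proposed new method: a desymmetrising catalytic enantioselective Diels–Alder reaction followed in the same flask by Weitz–Scheffer epoxidation, which closes the new six-membered carbocycle of the norbornene and the oxirane in one operation; the chiral titanium Lewis acid binds the dienone carbonyl and lets one of the two enantiotopic enones react with cyclopentadiene endo and syn to the C4 oxygen (the smaller and electronically syn-directing substituent, as known for 4-oxygenated cyclohexadienones), which fixes C4 and the four transient ring-fusion and bridgehead centres, and tBuOO− then attacks the remaining enone from the convex face, anti to both the norbornene and OSiEt3, which fixes C5 and C6 with the oxirane trans to the C4 oxygen; the closest known reaction types are the BINOL–titanium-catalysed enantioselective Diels–Alder reactions of 1,4-quinone monoketals and the exo epoxidation of cyclopentadiene–quinone adducts.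

Step 3
Reactants: 8 (1R,4S,4aR,6R,7S,8S,8aS)-6,7-epoxy-8-ethenyl-8-[(triethylsilyl)oxy]-1,4,4a,5,6,7,8,8a-octahydro-1,4-methanonaphthalen-5-one
Product: 9 (4S,5S,6R)-5,6-epoxy-4-ethenyl-4-[(triethylsilyl)oxy]cyclohex-2-en-1-one
Conditions: Ph2O, 250 °C, 20 min, N2 stream
Reagents that add atoms: none
Why: Retro-Diels–Alder cycloreversion, driven by loss of volatile cyclopentadiene and by enone conjugation, as used for cyclopentadiene-masked epoxyquinols; C4, C5 and C6 are not involved and the four transient stereocentres vanish.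

Step 4
Reactants: 9 (4S,5S,6R)-5,6-epoxy-4-ethenyl-4-[(triethylsilyl)oxy]cyclohex-2-en-1-one
Product: 10 (4S,5S,6R)-5,6-epoxy-4-ethenyl-2-iodo-4-[(triethylsilyl)oxy]cyclohex-2-en-1-one
Conditions: I2, pyridine, CH2Cl2, 0 °C → rt
Reagents that add atoms: iodine, II
Why: Johnson α-iodination of an enone (pyridine conjugate addition, iodination of the enolate, elimination), reliable for 4,4-disubstituted cyclohexenones; the isolated vinyl group and the oxirane are inert and no stereocentre changes.

Step 5
Reactants: 11 4-methylpentanal; 12 (triphenylphosphoranylidene)acetaldehyde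
Product: 13 (E)-6-methylhept-2-enal
Conditions: toluene, 80 °C
Reagents that add atoms: none
Why: Wittig olefination with a stabilised formylmethylene ylide gives the E enal selectively.

Step 6
Reactants: 13 (E)-6-methylhept-2-enal; 14 triethyl 4-phosphonocrotonate
Product: 15 ethyl (2E,4E,6E)-10-methylundeca-2,4,6-trienoate
Conditions: LiN(SiMe3)2, THF, −78 → 0 °C
Reagents that add atoms: none
Why: Vinylogous Horner–Wadsworth–Emmons olefination; the phosphonate brings its E alkene and the new C4=C5 bond forms E under thermodynamic control.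

Step 7
Reactants: 15 ethyl (2E,4E,6E)-10-methylundeca-2,4,6-trienoate
Product: 16 (2E,4E,6E)-10-methylundeca-2,4,6-trienamide
Conditions: AlMe3, NH4Cl, toluene, 0 → 50 °C
Reagents that add atoms: ammonium chloride, [NH4+].[Cl-]
Why: Weinreb aminolysis of an ester with the aluminium amide formed from AlMe3 and NH4Cl; attack is at the ester carbonyl only and the triene geometry is kept.

Step 8
Reactants: 10 (4S,5S,6R)-5,6-epoxy-4-ethenyl-2-iodo-4-[(triethylsilyl)oxy]cyclohex-2-en-1-one; 16 (2E,4E,6E)-10-methylundeca-2,4,6-trienamide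
Product: 17 (2E,4E,6E)-N-[(4S,5S,6R)-5,6-epoxy-4-ethenyl-1-oxo-4-(triethylsilyloxy)cyclohex-2-en-2-yl]-10-methylundeca-2,4,6-trienamide
Conditions: CuI (10 mol%), N,N′-dimethylethylenediamine (20 mol%), Cs2CO3, THF, 55 °C
Reagents that add atoms: none
Why: Goldberg-type copper-catalysed N-vinylation of a primary amide with a vinyl iodide (Buchwald conditions) with retention at the alkene; the silyl ether blocks Payne rearrangement of the trans epoxy alcohol under carbonate and no stereocentre is touched.

Step 9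
Reactants: 18 glutaconaldehyde potassium salt
Product: 19 (2E,4E)-5-bromopenta-2,4-dienal
Conditions: PPh3, Br2, CH2Cl2, 0 °C → rt
Reagents that add atoms: bromine, BrBr
Why: Deoxygenative bromination of a vinylogous formate by Ph3PBr2 (O-phosphonium formation, bromide addition–elimination) gives the known bromodienal in the thermodynamically preferred all-E geometry.

Step 10
Reactants: 19 (2E,4E)-5-bromopenta-2,4-dienal
Product: 20 (2E,4E)-5-bromopenta-2,4-dienoic acid
Conditions: NaClO2, NaH2PO4, 2-methylbut-2-ene, tBuOH/H2O, 0 °C → rt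
Reagents that add atoms: sodium chlorite, [Na+].[O-]Cl=O
Why: Pinnick oxidation of the enal to the acid; the alkene scavenger protects the bromodiene from hypochlorite and the E,E geometry is kept.

Step 11
Reactants: 21 cyclopentane-1,3-dione
Product: 22 2-(hydroxyimino)cyclopentane-1,3-dione
Conditions: NaNO2, aq. HCl, 0 °C
Reagents that add atoms: sodium nitrite, [Na+].[O-]N=O
Why: Nitrosation of the active methylene of a cyclic 1,3-dione followed by tautomerisation to the oxime.

Step 12
Reactants: 22 2-(hydroxyimino)cyclopentane-1,3-dione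
Product: 23 2-amino-3-hydroxycyclopent-2-en-1-one hydrochloride
Conditions: H2 (1 atm), 10% Pd/C, HCl, MeOH, rt
Reagents that add atoms: hydrogen chloride, Cl
Why: Catalytic hydrogenation of the oxime to the amine, trapped as the hydrochloride of the stable enol (vinylogous acid) form.

Step 13
Reactants: 20 (2E,4E)-5-bromopenta-2,4-dienoic acid; 23 2-amino-3-hydroxycyclopent-2-en-1-one hydrochloride
Product: 25 (2E,4E)-5-bromo-N-(2-hydroxy-5-oxocyclopent-1-en-1-yl)penta-2,4-dienamide, via acid chloride 24 (not isolated)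
Conditions: (COCl)2, DMF (cat.), CH2Cl2, 0 °C; then 23, Et3N, CH2Cl2/DMF, −20 °C → rt
Reagents that add atoms: oxalyl chloride, ClC(=O)C(=O)Cl (supplies the chlorine of 24; none of its atoms stay in 25)
Why: Acid chloride formation and N-acylation of the aminodione, any O-acyl isomer rearranging by O→N acyl shift; the bromodiene geometry is kept.

Step 14
Reactants: 17 (2E,4E,6E)-N-[(4S,5S,6R)-5,6-epoxy-4-ethenyl-1-oxo-4-(triethylsilyloxy)cyclohex-2-en-2-yl]-10-methylundeca-2,4,6-trienamide; 25 (2E,4E)-5-bromo-N-(2-hydroxy-5-oxocyclopent-1-en-1-yl)penta-2,4-dienamide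
Product: 26 (2E,4E,6E)-N-[(4S,5S,6R)-5,6-epoxy-4-{(1E,3E,5E)-7-[(2-hydroxy-5-oxocyclopent-1-en-1-yl)amino]-7-oxohepta-1,3,5-trien-1-yl}-1-oxo-4-(triethylsilyloxy)cyclohex-2-en-2-yl]-10-methylundeca-2,4,6-trienamide
Conditions: Pd(OAc)2 (10 mol%), Bu4NCl, NaHCO3, DMF, 45 °C, dark
Reagents that add atoms: none
Why: Mizoroki–Heck reaction under Jeffery conditions, in which the dienylpalladium bromide adds to the only terminal alkene with the new C–C bond at the unhindered carbon and β-hydride elimination, possible only away from the quaternary C4, gives the E alkene; the internal conjugated alkenes and the stereocentres are untouched.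

Step 15
Reactants: 26 (2E,4E,6E)-N-[(4S,5S,6R)-5,6-epoxy-4-{(1E,3E,5E)-7-[(2-hydroxy-5-oxocyclopent-1-en-1-yl)amino]-7-oxohepta-1,3,5-trien-1-yl}-1-oxo-4-(triethylsilyloxy)cyclohex-2-en-2-yl]-10-methylundeca-2,4,6-trienamide
Product: 27 (2E,4E,6E)-N-[(4S,5S,6R)-5,6-epoxy-4-hydroxy-4-{(1E,3E,5E)-7-[(2-hydroxy-5-oxocyclopent-1-en-1-yl)amino]-7-oxohepta-1,3,5-trien-1-yl}-1-oxocyclohex-2-en-2-yl]-10-methylundeca-2,4,6-trienamide
Conditions: HF·pyridine, pyridine, THF, 0 °C → rt
Reagents that add atoms: none
Why: Fluoride-mediated cleavage of the tertiary triethylsilyl ether under buffered conditions that spare the oxirane, the enol and the polyenes, so the base-sensitive free trans epoxy alcohol appears only in the last step with configuration unchanged.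

## Compound list

1 | 4,4-dimethoxycyclohexa-2,5-dien-1-one | COC1(OC)C=CC(=O)C=C1 | starting material
2 | vinylmagnesium bromide | C=C[Mg]Br | starting material
3 | bromomagnesium 1-ethenyl-4,4-dimethoxycyclohexa-2,5-dien-1-olate | C=CC1([O-])C=CC(OC)(OC)C=C1.[Mg+2].[Br-] | intermediate
4 | triethyl[(1-ethenyl-4,4-dimethoxycyclohexa-2,5-dien-1-yl)oxy]silane | C=CC1(O[Si](CC)(CC)CC)C=CC(OC)(OC)C=C1 | intermediate
5 | 4-ethenyl-4-[(triethylsilyl)oxy]cyclohexa-2,5-dien-1-one (achiral) | C=CC1(O[Si](CC)(CC)CC)C=CC(=O)C=C1 | intermediate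
6 | cyclopenta-1,3-diene | C1=CC=CC1 | starting material
7 | (1R,4S,4aR,8R,8aS)-8-ethenyl-8-[(triethylsilyl)oxy]-1,4,4a,5,8,8a-hexahydro-1,4-methanonaphthalen-5-one (endo adduct; norbornene on the face of OSiEt3) | O=C1[C@@H]2[C@@H]3C=C[C@@H](C3)[C@@H]2[C@@](O[Si](CC)(CC)CC)(C=C)C=C1 | intermediate
8 | (1R,4S,4aR,6R,7S,8S,8aS)-6,7-epoxy-8-ethenyl-8-[(triethylsilyl)oxy]-1,4,4a,5,6,7,8,8a-octahydro-1,4-methanonaphthalen-5-one (endo adduct; oxirane on the convex face, trans to OSiEt3 and cis to the vinyl group) | O=C1[C@@H]2[C@@H]3C=C[C@@H](C3)[C@@H]2[C@@](O[Si](CC)(CC)CC)(C=C)[C@H]2O[C@@H]12 | intermediate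
9 | (4S,5S,6R)-5,6-epoxy-4-ethenyl-4-[(triethylsilyl)oxy]cyclohex-2-en-1-one | O=C1C=C[C@@](O[Si](CC)(CC)CC)(C=C)[C@H]2O[C@@H]12 | intermediate
10 | (4S,5S,6R)-5,6-epoxy-4-ethenyl-2-iodo-4-[(triethylsilyl)oxy]cyclohex-2-en-1-one | O=C1C(I)=C[C@@](O[Si](CC)(CC)CC)(C=C)[C@H]2O[C@@H]12 | intermediate
11 | 4-methylpentanal | CC(C)CCC=O | starting material
12 | (triphenylphosphoranylidene)acetaldehyde | O=CC=P(c1ccccc1)(c1ccccc1)c1ccccc1 | starting material
13 | (E)-6-methylhept-2-enal | CC(C)CC/C=C/C=O | intermediate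
14 | triethyl 4-phosphonocrotonate, ethyl (E)-4-(diethoxyphosphoryl)but-2-enoate | CCOC(=O)/C=C/CP(=O)(OCC)OCC | starting material
15 | ethyl (2E,4E,6E)-10-methylundeca-2,4,6-trienoate | CC(C)CC/C=C/C=C/C=C/C(=O)OCC | intermediate
16 | (2E,4E,6E)-10-methylundeca-2,4,6-trienamide | CC(C)CC/C=C/C=C/C=C/C(N)=O | intermediate
17 | (2E,4E,6E)-N-[(4S,5S,6R)-5,6-epoxy-4-ethenyl-1-oxo-4-(triethylsilyloxy)cyclohex-2-en-2-yl]-10-methylundeca-2,4,6-trienamide | CC(C)CC/C=C/C=C/C=C/C(=O)NC1=C[C@@](O[Si](CC)(CC)CC)(C=C)[C@H]2O[C@H]2C1=O | intermediate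
18 | glutaconaldehyde potassium salt, potassium (1E,3E)-5-oxopenta-1,3-dien-1-olate | [K+].[O-]/C=C/C=C/C=O | starting material
19 | (2E,4E)-5-bromopenta-2,4-dienal | O=C/C=C/C=C/Br | intermediate
20 | (2E,4E)-5-bromopenta-2,4-dienoic acid | OC(=O)/C=C/C=C/Br | intermediate
21 | cyclopentane-1,3-dione | O=C1CCC(=O)C1 | starting material
22 | 2-(hydroxyimino)cyclopentane-1,3-dione | O=C1CCC(=O)C1=NO | intermediate
23 | 2-amino-3-hydroxycyclopent-2-en-1-one hydrochloride | NC1=C(O)CCC1=O.Cl | intermediate
24 | (2E,4E)-5-bromopenta-2,4-dienoyl chloride | ClC(=O)/C=C/C=C/Br | intermediate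
25 | (2E,4E)-5-bromo-N-(2-hydroxy-5-oxocyclopent-1-en-1-yl)penta-2,4-dienamide | O=C(/C=C/C=C/Br)NC1=C(O)CCC1=O | intermediate
26 | (2E,4E,6E)-N-[(4S,5S,6R)-5,6-epoxy-4-{(1E,3E,5E)-7-[(2-hydroxy-5-oxocyclopent-1-en-1-yl)amino]-7-oxohepta-1,3,5-trien-1-yl}-1-oxo-4-(triethylsilyloxy)cyclohex-2-en-2-yl]-10-methylundeca-2,4,6-trienamide | CC(C)CC/C=C/C=C/C=C/C(=O)NC1=C[C@@](O[Si](CC)(CC)CC)(/C=C/C=C/C=C/C(=O)NC2=C(O)CCC2=O)[C@H]2O[C@H]2C1=O | intermediate
27 | (2E,4E,6E)-N-[(4S,5S,6R)-5,6-epoxy-4-hydroxy-4-{(1E,3E,5E)-7-[(2-hydroxy-5-oxocyclopent-1-en-1-yl)amino]-7-oxohepta-1,3,5-trien-1-yl}-1-oxocyclohex-2-en-2-yl]-10-methylundeca-2,4,6-trienamide (CNP0304685.4) | CC(C)CC/C=C/C=C/C=C/C(=O)NC1=C[C@@](O)(/C=C/C=C/C=C/C(=O)NC2=C(O)CCC2=O)[C@H]2O[C@H]2C1=O | target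

## Step count and risks

Total step count: 15.

Longest linear sequence: 7 steps (steps 1, 2, 3, 4, 8, 14, 15; from 1 to 27).

The three steps most likely to fail:

**Step 2** (enantioselective desymmetrising Diels–Alder plus epoxidation). The catalyst has not been shown on a 4‑silyloxy‑4‑vinyl dienone, the face selectivity rests on analogy, and a Lewis acid could trigger a dienone–phenol shift of the vinyl group. The fallback sets out from 1 and 6 and comes back to the route at 8. Quinone monoketal 1 itself is taken through the (S)‑BINOL/TiCl2(OiPr)2‑catalysed Diels–Alder reaction with 6, a known reaction type for this class of dienophile, to give the endo enone ketal F1. It is epoxidised in the same flask (tBuOOH, DBU) on the convex face to the epoxy ketone ketal F2. The vinylcerium reagent made from 2 and CeCl3 (THF, −78 °C) then adds to the ketone of F2 from the convex face, that is syn to the oxirane, and Et3SiOTf traps the alkoxide to give the silyl ether ketal F3. Montmorillonite K10 in wet CH2Cl2 hydrolyses the ketal to 8. Here C4 is no longer set in the cycloaddition but by convex‑face carbonyl addition on the tricycle.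

**Step 8** (copper‑catalysed amidation). The weakly nucleophilic, poorly soluble trienamide must couple with a base‑sensitive iodo epoxy enone. The fallback sets out from 10 (with 13 and 12 for the aldehyde) and comes back at 17. Coupling of 10 with commercial 2‑(diethoxyphosphoryl)acetamide, a small and more acidic amide, under the same CuI/diamine catalysis with K3PO4 gives the phosphonoacetamide enamide F4. A second Wittig homologation of 13 with 12 gives (2E,4E)‑8‑methylnona‑2,4‑dienal F5. Masamune–Roush Horner–Wadsworth–Emmons olefination of F5 with F4 (LiCl, DBU, MeCN) builds the 2E double bond and delivers 17. The upper chain is thus assembled on the core after the C–N bond exists.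

**Step 14** (Heck coupling). A ligand‑free palladium catalyst must couple a dienyl bromide with a hindered allylic silyl ether in the presence of two polyenes and an acidic enol. The fallback sets out from 9 and comes back at 26. Cross‑metathesis of 9 with vinylboronic acid pinacol ester (second‑generation Hoveyda–Grubbs catalyst, CH2Cl2, 40 °C), done before any polyene is present, gives the E‑alkenyl boronate F6. Iodination (I2, pyridine) gives the iodo enone boronate F7, and CuI‑catalysed amidation with 16 gives the enamide boronate F8. Suzuki–Miyaura coupling of F8 with 25 (Pd(PPh3)4, K3PO4, THF/H2O, rt) gives 26.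

## Further compounds

F1 | step 2 | (1S,4R,4aS,8aR)-8,8-dimethoxy-1,4,4a,5,8,8a-hexahydro-1,4-methanonaphthalen-5-one (endo adduct of 1 and 6) | O=C1[C@H]2[C@H]3C=C[C@H](C3)[C@H]2C(OC)(OC)C=C1
F2 | step 2 | (1S,4R,4aS,6S,7R,8aR)-6,7-epoxy-8,8-dimethoxy-1,4,4a,5,6,7,8,8a-octahydro-1,4-methanonaphthalen-5-one (oxirane on the convex face) | O=C1[C@H]2[C@H]3C=C[C@H](C3)[C@H]2C(OC)(OC)[C@@H]2O[C@H]12
F3 | step 2 | (1R,4S,4aR,6R,7S,8S,8aS)-6,7-epoxy-8-ethenyl-5,5-dimethoxy-8-[(triethylsilyl)oxy]-1,4,4a,5,6,7,8,8a-octahydro-1,4-methanonaphthalene | COC1(OC)[C@@H]2[C@@H]3C=C[C@@H](C3)[C@@H]2[C@@](O[Si](CC)(CC)CC)(C=C)[C@H]2O[C@@H]12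
F4 | step 8 | diethyl (2-{[(4S,5S,6R)-5,6-epoxy-4-ethenyl-1-oxo-4-(triethylsilyloxy)cyclohex-2-en-2-yl]amino}-2-oxoethyl)phosphonate | CCOP(=O)(OCC)CC(=O)NC1=C[C@@](O[Si](CC)(CC)CC)(C=C)[C@H]2O[C@H]2C1=O
F5 | step 8 | (2E,4E)-8-methylnona-2,4-dienal | CC(C)CC/C=C/C=C/C=O
F6 | step 14 | (4S,5S,6R)-5,6-epoxy-4-[(E)-2-(4,4,5,5-tetramethyl-1,3,2-dioxaborolan-2-yl)ethenyl]-4-[(triethylsilyl)oxy]cyclohex-2-en-1-one | O=C1C=C[C@@](O[Si](CC)(CC)CC)(/C=C/B3OC(C)(C)C(C)(C)O3)[C@H]2O[C@@H]12
F7 | step 14 | (4S,5S,6R)-5,6-epoxy-2-iodo-4-[(E)-2-(4,4,5,5-tetramethyl-1,3,2-dioxaborolan-2-yl)ethenyl]-4-[(triethylsilyl)oxy]cyclohex-2-en-1-one | O=C1C(I)=C[C@@](O[Si](CC)(CC)CC)(/C=C/B3OC(C)(C)C(C)(C)O3)[C@H]2O[C@@H]12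
F8 | step 14 | (2E,4E,6E)-N-{(4S,5S,6R)-5,6-epoxy-1-oxo-4-[(E)-2-(4,4,5,5-tetramethyl-1,3,2-dioxaborolan-2-yl)ethenyl]-4-(triethylsilyloxy)cyclohex-2-en-2-yl}-10-methylundeca-2,4,6-trienamide | CC(C)CC/C=C/C=C/C=C/C(=O)NC1=C[C@@](O[Si](CC)(CC)CC)(/C=C/B3OC(C)(C)C(C)(C)O3)[C@H]2O[C@H]2C1=O
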